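Reagent is conserved in my ledger: a mole charged either stands in the flask or was spent, one mole per substrate taken to single product and one more per single product taken on to double product.

| flask | substrate | reagent | remark | time |
|---|---|---|---|---|
| alpha | 0.095 M | 0.13 M | run made earlier |  |
| theta | 0.095 M | 0.27 M | run made earlier |  |
| west | 0.095 M | 0.237 M |  | 25 h |
| north | 0.095 M | 0.114 M |  | 25 h |

| run | time / h | single product / % | substrate / % |
|---|---|---|---|
| alpha | 0.833 | 45.3 | 47.4 |
| alpha | 2.50 | 69.2 | 18.6 |
| alpha | 4.00 | 75.8 | 11.5 |
| alpha | 6.00 | 78.6 | 6.8 |
| alpha | 10.0 | 76.9 | 3.0 |
| alpha | 12.0 | 78.3 | 1.8 |
| theta | 1.00 | 73.7 | 15.1 |
| theta | 1.50 | 80.1 | 7.3 |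
| theta | 3.00 | 74.7 | 1.3 |
| theta | 5.00 | 65.5 | 1.0 |
| theta | 8.00 | 49.5 | 0 |
| theta | 12.0 | 31.6 | 1.3 |

(readings scatter by 1 percentage point)

- a reading or a percentage of single product counts all its forms, free or not

- which of these holds the largest part of the substrate at the end of west (single product / double product / substrate)
- which of these holds the largest part of the substrate at the end of north (single product / double product / substrate)
- final single product in west, as a percentage of the substrate charged

1. I set the zero of the scale at one equivalent, where each substrate gets one reagent and double product has nothing to draw on. The surplus s, reagent charged less substrate charged, over substrate charged, is 149 % in west. Once substrate has reacted, s is the ceiling on double product.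

2. In the alpha run s is 36.8 %, and the last reading leaves 19.9 % outside single product and substrate, which I book as double product, less than that ceiling.

3. North has s = 20.0 %, so I expect single product to lead there. West holds more than two reagent per substrate, so its ceiling lies above the whole charge. West also runs twice as long as the theta run, whose single product fell from 65.5 % to 31.6 % between 5.00 h and 12.0 h, so I expect double product to lead in west.

The forecast makes the same two choices, double product for west and single product for north, and puts n at 11 %, within 4 % to 21 %, holding that “the second step is first order in reagent but nearly zero order in single product”.

West gives 8.40 % of single product and 87.6 % of double product; north gives 77.9 % and 16.3 %, under its ceiling.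

    substrate + reagent → single product + by-product (k = 9.00 /M/h)
    reagent + single product → double product + by-product (k = 6.80 /M/h)
    single product ⇌ isomer of the product (K = 0.740, k = 0.720 /h)
    crystals ⇌ single product, rate k4*(cs4 - [single product]) while solid is left; crystals form when [single product] > cs4 (solubility = 5.10 mM, k = 120 /h)

West's books close: s less its double product, turned to reagent's own charge, is 24.8 %, and the reagent left in west is 25 %. The neighbouring flask is west with 0.38 M of substrate, that is 0.624 equiv of reagent. In that flask s is −37.6 %, reagent becomes the limiting reagent, and 0 % of it stands at the end. That deficit plus the flask's 1.32 % of double product books 38.9 % of substrate unreacted, and the flask holds 39 % of substrate beside 58.7 % of single product.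

The readings stem from a simulated flask with made-up constants; the scatter is artificial.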